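**Retrosynthetic overview**
1. Target ⇐ allyl β-keto ester 25 by Pd-catalysed decarboxylative protonation (sets C2).
2. 25 ⇐ aldehyde/lactone/ester 22 by a one-pot Dieckmann / aldol / lactonisation cascade that closes rings A, F and E and sets C20 and C19.
3. 22 ⇐ bridged amino-lactone ketone 18 (ring B already closed) by one-carbon homologation of the C14 ketone and a deconjugative Michael addition (sets C14).
4. 18 ⇐ exo-methylene dienone 9 by a formal [3+2] annulation with methyl isocyanoacetate (C20–C21 and C22–C23 bonds, quaternary C22), then imine cleavage, lactonisation, ozonolysis and reductive amination.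
5. 9 ⇐ cycloheptanone via the 2,6-dienone, two catalytic asymmetric conjugate additions (C9, C6) and a cyclopentene annulation. Ring order: C → D → temporary pyrroline/δ-lactone → B → A + F + E.

Assumption: atom labels C1–C24 (N4, O18 = lactone ring oxygen) follow the atom order of the target SMILES; C2 is carried as an unassigned mixture from 16 to 25 and is set in step 14; nothing here has been run, and selectivities are predictions.

**Step 1**
Reactants: 1 cycloheptanone
Product: 2 cyclohepta-2,6-dien-1-one
Conditions: IBX (2.5 equiv), DMSO/PhF, 75 °C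
Reagents that add atoms: none
Why: IBX dehydrogenation of a ketone to the enone, run twice on the symmetrical ketone by control of stoichiometry and temperature.

**Step 2**
Reactants: 2 cyclohepta-2,6-dien-1-one; 3 [2-(1,3-dioxolan-2-yl)ethyl]magnesium bromide
Product: 4 (6S)-6-[2-(1,3-dioxolan-2-yl)ethyl]cyclohept-2-en-1-one
Conditions: CuCl (5 mol %), Taniaphos (6 mol %, enantiomer giving 6S), Et2O, −60 °C; aq. NH4Cl
Reagents that add atoms: none
Why: Cu-catalysed asymmetric conjugate addition of a Grignard reagent sets C9 under ligand control, and the magnesium dienolate formed blocks a second addition so the far enone returns on protonation.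

**Step 3**
Reactants: 4 (6S)-6-[2-(1,3-dioxolan-2-yl)ethyl]cyclohept-2-en-1-one; 5 (E)-prop-1-enylboronic acid
Product: 6 (3S,6S)-3-[2-(1,3-dioxolan-2-yl)ethyl]-6-[(E)-prop-1-enyl]cycloheptan-1-one (substituents cis)
Conditions: [Rh(OH)((S)-BINAP)]2 (2.5 mol %), dioxane/H2O 10:1, 35 °C
Reagents that add atoms: none
Why: Rh-catalysed asymmetric 1,4-addition of an alkenylboronic acid (Hayashi–Miyaura) sets C6 under catalyst control, cis to the C9 side chain.

**Step 4**
Reactants: 6 (3S,6S)-3-[2-(1,3-dioxolan-2-yl)ethyl]-6-[(E)-prop-1-enyl]cycloheptan-1-one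
Product: 8 (3aS,6S)-6-[(E)-prop-1-enyl]-3,3a,4,5,6,7-hexahydroazulen-8(2H)-one, via keto aldehyde 7 (not isolated)
Conditions: 2 M HCl, THF, 60 °C
Reagents that add atoms: none
Why: Acetal hydrolysis then intramolecular aldol condensation (cyclopentene annulation) closes ring D through the only α-carbon that gives a fused five-membered ring, placing the C12=C13 alkene without touching C9 or C6.

**Step 5**
Reactants: 8 (3aS,6S)-6-[(E)-prop-1-enyl]-3,3a,4,5,6,7-hexahydroazulen-8(2H)-one
Product: 9 (3aR,6R)-7-methylidene-6-[(E)-prop-1-enyl]-3,3a,4,5,6,7-hexahydroazulen-8(2H)-one (same spatial arrangement as 8)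
Conditions: (CH2O)n, i-Pr2NH2+ CF3CO2− (1 equiv), THF, 65 °C
Reagents that add atoms: formaldehyde (from paraformaldehyde), C=O
Why: Mannich-type α-methylenation at C22, the only enolisable α-position of the enone, installs C21 as a reactive exo-methylene acceptor.

**Step 6**
Reactants: 9 (3aR,6R)-7-methylidene-6-[(E)-prop-1-enyl]-3,3a,4,5,6,7-hexahydroazulen-8(2H)-one; 10 methyl isocyanoacetate
Product: 11 methyl 8-oxo-6-[(E)-prop-1-enyl]-2,3,3a,4,4',5,5',6-octahydro-8H-spiro[azulene-7,3'-pyrrole]-5'-carboxylate (C22 spiro; N4=C23H; C23 anti to propenyl; CO2Me cis to C14=O)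
Conditions: AgOAc (5 mol %), DBU (10 mol %), MeCN, 0 °C → rt
Reagents that add atoms: none
Why: Formal [3+2] cycloaddition of an isocyanoacetate (Michael addition of C20 to C21, then 5-endo-dig attack of the C22 enolate on the isocyanide carbon C23) builds the quaternary C22 with C23 entering anti to the C6 propenyl group, while the acidic C20–H equilibrates to the epimer with the ester trans to the C6 branch.

**Step 7**
Reactants: 11 spiro-pyrroline ester
Product: 13 methyl 2-[(tert-butoxycarbonyl)amino]-3-[7-(hydroxymethyl)-8-oxo-6-[(E)-prop-1-enyl]-2,3,3a,4,5,6,7,8-octahydroazulen-7-yl]propanoate, via N-Boc hemiaminal 12 (not isolated)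
Conditions: Boc2O, THF/H2O, rt; then NaBH4, MeOH, −20 °C
Reagents that add atoms: di-tert-butyl dicarbonate, CC(C)(C)OC(=O)OC(=O)OC(C)(C)C; water, O
Why: N-acylation and hydration of the cyclic imine give a hemiaminal whose ring-opened aldehyde is reduced by borohydride (reductive ring opening), freeing C23 as CH2OH and N4 as NHBoc while the hindered C14 enone survives.

**Step 8**
Reactants: 13 N-Boc amino alcohol ester; 14 allyl methacrylate
Product: 16 allyl 2-methyl-3-[(spiro δ-lactone-3'-yl)amino]propanoate (N4–C3H2–C2H(CH3)–CO2allyl on the spiro[azulene-7,5'-oxane]-2',8-dione; C2 mixture), via amino lactone 15 (not isolated)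
Conditions: TFA, CH2Cl2, 0 °C → rt, evaporate; then Et3N, neat 14, BHT, 60 °C
Reagents that add atoms: none
Why: Acidolysis removes Boc and closes the δ-lactone C23–O–C24(=O), which masks the C23 hydroxyl and activates C24, and aza-Michael addition of the primary amine to the methacrylate then attaches C3, C2 and C1.

**Step 9**
Reactants: 16 N-alkylated amino lactone
Product: 18 bridged amino-lactone ketone (2-oxa-6-azabicyclo[3.3.1]nonan-3-one with bridges N4–C5–C6, C21 and C24(=O)–O–C23 between C20 and C22, fused at C6–C22 to the hexahydroazulen-8-one; N4 bears CH2CH(CH3)CO2allyl), via C5 aldehyde 17 (not isolated)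
Conditions: O3, TFA (1.1 equiv), CH2Cl2/MeOH, −78 °C; Me2S; evaporate; NaBH(OAc)3, NaOAc, DCE, rt
Reagents that add atoms: none
Why: Ozonolysis cleaves the electron-rich disubstituted propenyl alkene in preference to the enone and the allyl ester alkenes (amine protected as its salt), and intramolecular reductive amination then closes ring B, which is possible only with N4 cis to C6 as set in step 6.

**Step 10**
Reactants: 18 bridged amino-lactone ketone
Product: 19 C14 spiro-oxirane of 18 (oxirane CH2 = C19; C14 epimers)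
Conditions: Me3S+ I−, n-BuLi, THF, −10 → 0 °C
Reagents that add atoms: trimethylsulfonium iodide, C[S+](C)C.[I-]
Why: Corey–Chaykovsky epoxidation, in which the small sulfonium ylide adds 1,2 to the enone carbonyl faster than to the lactone or ester and delivers C19, the C14 configuration being irrelevant because it is erased in steps 11 and 12.

**Step 11**
Reactants: 19 C14 spiro-oxirane
Product: 20 C14 carbaldehyde of the same tetracycle (C14–H; CHO = C19; C12=C13 retained)
Conditions: BF3·OEt2 (2.2 equiv), CH2Cl2, −78 °C; Et3N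
Reagents that add atoms: none
Why: Meinwald rearrangement, in which Lewis-acid opening to the allylic C14 cation is followed by a 1,2-hydride shift from C19 to give the β,γ-unsaturated aldehyde, the amine being tied up as its BF3 adduct.

**Step 12**
Reactants: 20 C14 carbaldehyde; 21 methyl acrylate
Product: 22 C14-quaternary aldehyde (20 bearing CH2CH2CO2CH3 at C14 on the face of C23)
Conditions: DBU (0.3 equiv), MeCN, 0 °C → rt
Reagents that add atoms: none
Why: Deconjugative α-selective Michael addition of the extended enolate of the aldehyde forms the quaternary C14 with the acrylate entering from the face opposite the ring-B cage (N4, C5, C20, C21), so that C15 is syn to C23 and the C19 aldehyde points toward C20.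

**Step 13**
Reactants: 22 C14-quaternary aldehyde
Product: 25 allyl ester of the target 2-carboxylic acid (target skeleton with C2(CH3)(CO2allyl); free C23H2OH), via Dieckmann keto aldehyde 23 (not isolated), via aldol hydroxy ester 24 (not isolated)
Conditions: KOtBu (1.5 equiv), THF, −40 → 0 °C; AcOH
Reagents that add atoms: none
Why: A Dieckmann condensation of the C2 ester enolate on the lactone carbonyl C24 closes ring A and releases C23–OH, the resulting C20 enolate undergoes intramolecular aldol addition to the C19 aldehyde (ring F, with C20 fixed by the bridging geometry of ring B), and under reversible aldol conditions only the C19 alkoxide syn to the C15 chain can lactonise onto the methyl ester (ring E), which fixes C19.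

**Step 14**
Reactants: 25 allyl β-keto ester
Product: 26 target CNP0180795.1
Conditions: Pd(OAc)2 (10 mol %), t-Bu-PHOX (12.5 mol %, enantiomer giving 2R), HCO2H, 4 Å MS, dioxane, 40 °C
Reagents that add atoms: none
Why: Pd-catalysed decarboxylative protonation of the allyl β-keto ester gives a chiral Pd enolate that is protonated at C2 under ligand control (2R), the substrate itself having little facial bias at this remote centre.

**Compound list**
1 | cycloheptanone | O=C1CCCCCC1 | starting material
2 | cyclohepta-2,6-dien-1-one | O=C1C=CCCC=C1 | intermediate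
3 | [2-(1,3-dioxolan-2-yl)ethyl]magnesium bromide | Br[Mg]CCC1OCCO1 | starting material
4 | (6S)-6-[2-(1,3-dioxolan-2-yl)ethyl]cyclohept-2-en-1-one | O=C1C=CCC[C@@H](CCC2OCCO2)C1 | intermediate
5 | (E)-prop-1-enylboronic acid | C/C=C/B(O)O | starting material
6 | (3S,6S)-3-[2-(1,3-dioxolan-2-yl)ethyl]-6-[(E)-prop-1-enyl]cycloheptan-1-one | O=C1C[C@@H](/C=C/C)CC[C@@H](CCC2OCCO2)C1 | intermediate
7 | 3-[3-oxo-5-((E)-prop-1-enyl)cycloheptyl]propanal, configured as 6 (not isolated) | O=C1C[C@@H](/C=C/C)CC[C@@H](CCC=O)C1 | intermediate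
8 | (3aS,6S)-6-[(E)-prop-1-enyl]-3,3a,4,5,6,7-hexahydroazulen-8(2H)-one | O=C1C[C@@H](/C=C/C)CC[C@H]2CCC=C12 | intermediate
9 | (3aR,6R)-7-methylidene-6-[(E)-prop-1-enyl]-3,3a,4,5,6,7-hexahydroazulen-8(2H)-one | O=C1C(=C)[C@@H](/C=C/C)CC[C@H]2CCC=C12 | intermediate
10 | methyl isocyanoacetate | [C-]#[N+]CC(=O)OC | starting material
11 | methyl 8-oxo-6-[(E)-prop-1-enyl]-octahydro-8H-spiro[azulene-7,3'-pyrrole]-5'-carboxylate (1-pyrroline, C22 spiro) | O=C1[C@]2(C=N[C@@H](C(=O)OC)C2)[C@@H](/C=C/C)CC[C@H]3CCC=C13 | intermediate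
12 | N-Boc 2'-hydroxypyrrolidine (hemiaminal) form of 11 (not isolated) | O=C1[C@]2(C(O)N(C(=O)OC(C)(C)C)[C@@H](C(=O)OC)C2)[C@@H](/C=C/C)CC[C@H]3CCC=C13 | intermediate
13 | methyl 2-[(tert-butoxycarbonyl)amino]-3-[7-(hydroxymethyl)-8-oxo-6-[(E)-prop-1-enyl]-octahydroazulen-7-yl]propanoate | O=C1[C@@](CO)(C[C@@H](NC(=O)OC(C)(C)C)C(=O)OC)[C@@H](/C=C/C)CC[C@H]2CCC=C12 | intermediate
14 | allyl methacrylate | C=C(C)C(=O)OCC=C | starting material
15 | 3'-amino-6-[(E)-prop-1-enyl]-spiro[hexahydroazulene-7,5'-oxane]-2',8-dione (not isolated) | O=C1[C@]2(COC(=O)[C@H](N)C2)[C@@H](/C=C/C)CC[C@H]3CCC=C13 | intermediate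
16 | allyl 2-methyl-3-[(spiro lactone-3'-yl)amino]propanoate (N-alkylated 15, C2 mixture) | O=C1[C@]2(COC(=O)[C@H](NCC(C)C(=O)OCC=C)C2)[C@@H](/C=C/C)CC[C@H]3CCC=C13 | intermediate
17 | 6-formyl analogue of 16 (C5 aldehyde, not isolated) | O=C1[C@]2(COC(=O)[C@H](NCC(C)C(=O)OCC=C)C2)[C@@H](C=O)CC[C@H]3CCC=C13 | intermediate
18 | bridged amino-lactone ketone (ring B closed; 2-oxa-6-azabicyclo[3.3.1]nonan-3-one fused to the azulen-8-one) | O=C1[C@@]23COC(=O)[C@@H](C2)N(CC(C)C(=O)OCC=C)C[C@H]3CC[C@H]4CCC=C14 | intermediate
19 | C14 spiro-oxirane of 18 | C1OC12[C@@]34COC(=O)[C@@H](C3)N(CC(C)C(=O)OCC=C)C[C@H]4CC[C@H]5CCC=C25 | intermediate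
20 | C14 carbaldehyde (CHO = C19) | O=CC1[C@@]23COC(=O)[C@@H](C2)N(CC(C)C(=O)OCC=C)C[C@H]3CC[C@H]4CCC=C14 | intermediate
21 | methyl acrylate | C=CC(=O)OC | starting material
22 | C14-quaternary aldehyde with CH2CH2CO2CH3 | O=C[C@@]1(CCC(=O)OC)[C@@]23COC(=O)[C@@H](C2)N(CC(C)C(=O)OCC=C)C[C@H]3CC[C@H]4CCC=C14 | intermediate
23 | Dieckmann keto aldehyde (ring A closed, C23H2OH free; not isolated) | O=C[C@@]1(CCC(=O)OC)[C@@]2(CO)CC3C(=O)C(C)(C(=O)OCC=C)CN3C[C@H]2CC[C@H]4CCC=C14 | intermediate
24 | aldol hydroxy ester (ring F closed, C19–OH; not isolated) | CC1(C(=O)OCC=C)CN2C[C@H]3CC[C@H]4CCC=C4[C@@]5(CCC(=O)OC)[C@H](O)[C@@]2(C[C@@]35CO)C1=O | intermediate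
25 | allyl ester of the target 2-carboxylic acid (C2 quaternary, mixture) | CC1(C(=O)OCC=C)CN2C[C@H]3CC[C@H]4CCC=C4[C@@]45CCC(=O)O[C@@H]4[C@@]2(C[C@@]35CO)C1=O | intermediate
26 | CNP0180795.1 | C[C@@H]1CN2C[C@H]3CC[C@H]4CCC=C4[C@@]45CCC(=O)O[C@@H]4[C@@]2(C[C@@]35CO)C1=O | target

**Step count:** 14 steps in total; the longest linear sequence is 14 steps (from cycloheptanone).

**Steps most likely to fail**

Step 13 (three-ring cascade). The Dieckmann closure gives a non-enolisable β-keto ester and could revert, or the aldol could stall. The fallback sets out from 22 and returns at 25. LiHMDS in THF at −78 °C with Et3SiCl present closes ring A and traps the released C23 alkoxide, giving the triethylsilyl ether keto aldehyde F4. Soft enolisation (MgBr2·OEt2, i-Pr2NEt, CH2Cl2) then effects the C20-to-C19 aldol and lactonisation to the triethylsilyl ether lactone F5. HF·pyridine removes the silyl group to give 25.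

Step 10 (epoxidation of the hindered C14 ketone). The ketone sits next to the quaternary C22 and may resist the ylide, or the lactone may compete. The fallback sets out from 18 and returns at 20, replacing steps 10 and 11. A Wittig reaction with methoxymethylenetriphenylphosphorane (Ph3P+CH2OMe Cl−, KHMDS, THF) gives the methyl dienol ether F3. Hydrolysis with aqueous oxalic acid in THF gives aldehyde 20.

Step 6 (spiro-annulation setting C22). The cyclisation must form the quaternary centre on the correct face and must not isomerise the imine. The fallback sets out from 9 and returns at 15. DBU-catalysed Michael addition of dimethyl 2-[(tert-butoxycarbonyl)amino]malonate to the exo-methylene group is followed in the same flask by aqueous formaldehyde/K2CO3; aldol at C22 anti to the propenyl group and lactonisation give the malonate-derived lactone ester F1. Krapcho demethoxycarbonylation (LiCl, wet DMSO, 130 °C) gives the N-Boc amino lactone F2. TFA then releases 15, which continues through the aza-Michael stage of step 8 to 16.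

**Further compounds**
F1 | step 6 | malonate-derived lactone ester (3'-(Boc-amino)-3'-methoxycarbonyl spiro lactone) | O=C1[C@]2(COC(=O)C(NC(=O)OC(C)(C)C)(C(=O)OC)C2)[C@@H](/C=C/C)CC[C@H]3CCC=C13
F2 | step 6 | N-Boc amino lactone (N-Boc derivative of 15) | O=C1[C@]2(COC(=O)[C@H](NC(=O)OC(C)(C)C)C2)[C@@H](/C=C/C)CC[C@H]3CCC=C13
F3 | step 10 | methyl dienol ether (C14=C19H–OCH3, E/Z mixture) | COC=C1[C@@]23COC(=O)[C@@H](C2)N(CC(C)C(=O)OCC=C)C[C@H]3CC[C@H]4CCC=C14
F4 | step 13 | triethylsilyl ether keto aldehyde (C23–OSiEt3 derivative of 23) | O=C[C@@]1(CCC(=O)OC)[C@@]2(CO[Si](CC)(CC)CC)CC3C(=O)C(C)(C(=O)OCC=C)CN3C[C@H]2CC[C@H]4CCC=C14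
F5 | step 13 | triethylsilyl ether lactone (C23–OSiEt3 derivative of 25) | CC1(C(=O)OCC=C)CN2C[C@H]3CC[C@H]4CCC=C4[C@@]45CCC(=O)O[C@@H]4[C@@]2(C[C@@]35CO[Si](CC)(CC)CC)C1=O
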